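**Retrosynthetic overview**
1. The target is reached from the 3α,8α,9α-triol by acylating its two equatorial hydroxyls with two equivalents of hex-2-ynoic acid and semihydrogenating; the triol comes from a C8 ketone (axial-selective hydride) whose C7 isopropenyl group is put on a 6-en-8-one by α-iodination, Suzuki coupling and conjugate reduction.
2. The 6-en-8-one comes from a trans-fused 8-methoxy-7-ene-6,9-dione by hydride reduction and acid hydrolysis, a 1,3-carbonyl transposition that deletes the auxiliary C6 oxygen.
3. Key disconnection (ring A): C1–C10 and C4–C5 by a Diels–Alder reaction between the C5=C10 bond of 2-methoxy-5-methyl-1,4-benzoquinone (ring B at a higher oxidation level) and 4-silyloxy-2H-thiopyran (C1–C4), whose S–CH2 unit is a temporary ring that delivers the C4 methyl cis to the C5 methyl and is later cut out with nickel.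
4. Enabling feature: ring A (C1–C5, C10) carries oxygen on C3 and shares the C5–C10 bond with ring B, whose C9 next to C10 is oxygenated; C2=C3(O) is therefore a [4+2] retron (2-oxydiene plus enone), and the C8/C9 oxygens together with C6 map onto a p-quinone ring.
5. Ring order: ring B is bought as the quinone, ring A is closed in the key step, and the thia-bridge is opened directly afterwards.

Key step: step 3

Numbering in names: decalin atoms as in eremophilanes (ring A = C1–C5 and C10; ring B = C5–C10; methyls on C4 and C5, isopropenyl on C7); β is the face of the C5 methyl, α the opposite face.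
Assumption: (S)-BINOL is taken to be the ligand enantiomer that gives the adduct of step 3 as drawn; if the sense of induction is the opposite, (R)-BINOL is used with nothing else changed.

**Route**

Step 1
Reactants: 1 thian-4-one
Product: 3 2,3-dihydro-4H-thiopyran-4-one, via 2-chlorothian-4-one 2 (not isolated)
Conditions: NCS, pyridine, CH2Cl2, 0 °C to rt
Reagents that add atoms: none
Why: α-Chlorination of the sulfide by NCS (via the chlorosulfonium ion, Pummerer-type) and pyridine-induced loss of HCl should give the vinylogous thioester; no stereocenter is formed.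

Step 2
Reactants: 3 2,3-dihydro-4H-thiopyran-4-one
Product: 4 4-(triisopropylsilyloxy)-2H-thiopyran
Conditions: i-Pr3SiOTf, Et3N, CH2Cl2, 0 °C
Reagents that add atoms: triisopropylsilyl trifluoromethanesulfonate, CC(C)[Si](OS(=O)(=O)C(F)(F)F)(C(C)C)C(C)C
Why: Soft enolization (silyl triflate/amine) on the saturated α'-side should give the cross-conjugated silyl dienol ether, a diene locked s-cis by its ring; no stereocenter is formed.

Step 3
Reactants: 5 2-methoxy-5-methyl-1,4-benzoquinone; 4 4-(triisopropylsilyloxy)-2H-thiopyran
Product: 6 thia-bridged cis-enedione adduct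
Conditions: (S)-BINOL, TiCl2(OiPr)2 (20 mol% each), 4 Å MS, toluene/CH2Cl2, −40 °C
Reagents that add atoms: none
Why: Proposed new method: the BINOL–titanium Lewis acid is expected to chelate the C9 carbonyl and the neighbouring methoxy oxygen of 5 and so lower the LUMO of the C5=C10 alkene, to which the s-cis-locked silyloxydiene 4 adds in a concerted but asynchronous endo [4+2] cycloaddition (bond to C5 leading); the closest known reaction types are the Diels–Alder reactions of 4-silyloxy-2H-thiopyrans with activated alkenes (cis-diene surrogates) and the BINOL–titanium-catalysed enantioselective Diels–Alder reaction of 2-methoxybenzoquinones with silyloxydienes, and only their combination on a methyl-bearing quinone alkene is new. Ring A is closed as a six-membered carbocycle in the suprafacial [4π+2π] mode (C1–C10 and C4–C5 formed together), and because the diene is cyclic it emerges as a 2-thiabicyclo[2.2.2]octene with S–CH2 spanning C1 and C4. The quaternary C5 takes its absolute configuration from the quinone face left open by the BINOL ligand, C10–H is cis to the C5 methyl through suprafacial addition to the ring alkene, and C1 and C4 are fixed by the endo transition state, in which the S–CH2 bridge lies on the side of the exo C5 methyl, so that the carbon that becomes the C4 methyl is cis to the C5 methyl. The step needs site selectivity (C5=C10 over C7=C8, secured by the methoxy group, which turns C7=C8 into an unreactive vinylogous ester), regioselectivity (the nucleophilic diene terminus, β to the silyloxy group and remote from sulfur, must bond to C5, secured by activation through C9=O, which makes C5 the β-carbon), endo selectivity (quinone carbonyls under the diene) and face selectivity (catalyst).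

Step 4
Reactants: 6 thia-bridged cis-enedione adduct
Product: 7 cis-fused silyl enol ether enedione
Conditions: Raney Ni (acetone-deactivated, washed neutral), THF/EtOH, 0 °C
Reagents that add atoms: none
Why: Reductive desulfurization (hydrogenolysis of both C–S bonds on nickel, the C1–S bond being allylic) should open the temporary ring to C1H2 and the C4 methyl without touching C4, C5 or C10, and cold, neutral, deactivated nickel is chosen to spare the vinylogous ester, the ketones and the silyl enol ether.

Step 5
Reactants: 7 cis-fused silyl enol ether enedione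
Product: 9 trans-fused silyl enol ether enedione, via lithium dienolate 8 (not isolated)
Conditions: LiN(SiMe3)2, THF, −78 °C; then AcOH, −78 °C
Reagents that add atoms: none
Why: Enolization at C10, the only acidic C–H, and kinetic axial protonation of the dienolate on the α-face, anti to the adjacent axial C5 methyl, should invert C10 to the trans ring fusion (enolate epimerization).

Step 6
Reactants: 9 trans-fused silyl enol ether enedione
Product: 11 9β-hydroxy-6-ene-3,8-dione, via enol-ether diol 10 (not isolated)
Conditions: LiAlH4, THF, −40 to 0 °C; then 2 M HCl, THF, rt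
Reagents that add atoms: water, O
Why: Hydride 1,2-reduction of both carbonyls followed by acid hydrolysis of the enol ether with loss of the C6 hydroxyl (Stork–Danheiser-type reduction/hydrolysis transposition of a vinylogous ester) should give the 6-en-8-one without the auxiliary C6 oxygen, the acid also unmasks the C3 ketone (next to which the equatorial 4β-methyl is the more stable epimer and should persist), and the C9 carbinol (hydride expected anti to the C5 methyl, 9β) is corrected in step 8.

Step 7
Reactants: 11 9β-hydroxy-6-ene-3,8-dione
Product: 12 3α,9β-dihydroxy-6-en-8-one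
Conditions: (R)-selective ketoreductase, NADP+ (cat.), i-PrOH, phosphate buffer pH 7, DMSO (5%), 30 °C
Reagents that add atoms: none
Why: Enzymatic carbonyl reduction: a ketoreductase should accept the unconjugated C3 ketone but not the hindered enone and deliver hydride to the β-face, which is syn to the axial C5 methyl and therefore disfavoured for small hydride reagents, giving the equatorial (3R)-alcohol and raising the enantiomeric purity.

Step 8
Reactants: 12 3α,9β-dihydroxy-6-en-8-one
Product: 13 3α,9α-dihydroxy-6-en-8-one
Conditions: K2CO3 (0.2 equiv), degassed MeOH, rt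
Reagents that add atoms: none
Why: Base-mediated epimerization α to the ketone through the enediolate (C9 is the only enolizable position) should move the axial 9β-hydroxyl, which is syn-diaxial to the C5 methyl, to the equatorial 9α position under thermodynamic control.

Step 9
Reactants: 13 3α,9α-dihydroxy-6-en-8-one
Product: 14 7-iodo enone
Conditions: I2, pyridine, CH2Cl2, rt
Reagents that add atoms: iodine, II
Why: α-Iodination of the enone by the pyridine addition/iodination/elimination sequence (Baylis–Hillman-type α-halogenation) should functionalize C7; no stereocenter is formed.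

Step 10
Reactants: 14 7-iodo enone; 15 isopropenylboronic acid pinacol ester
Product: 16 7-isopropenyl dienone
Conditions: Pd(dppf)Cl2 (5 mol%), K3PO4, dioxane/H2O, 60 °C
Reagents that add atoms: none
Why: Suzuki–Miyaura coupling of the α-iodoenone with the alkenylboronate should form the C7–isopropenyl bond; no stereocenter is formed.

Step 11
Reactants: 16 7-isopropenyl dienone
Product: 17 7α-isopropenyl-3α,9α-dihydroxy-8-ketone
Conditions: [(Ph3P)CuH]6 (0.4 equiv), H2O (2 equiv), degassed benzene, rt
Reagents that add atoms: none
Why: Copper hydride conjugate reduction should deliver hydride to C6, and the resulting dienolate is protonated at its α-carbon C7 in the axial sense (from the β-face), which places the isopropenyl group equatorial (7α) and avoids a syn-diaxial clash with the C5 methyl.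

Step 12
Reactants: 17 7α-isopropenyl-3α,9α-dihydroxy-8-ketone
Product: 18 3α,8α,9α-triol
Conditions: LiBH(s-Bu)3 (3.5 equiv), THF, −78 °C; then H2O
Reagents that add atoms: none
Why: The bulky trialkylborohydride should attack the C8 ketone along the equatorial trajectory between its two equatorial neighbours and give the axial 8α-alcohol cis to both (the known outcome for 2-substituted cyclohexanones, α-isopropenyl ketones included).

Step 13
Reactants: 18 3α,8α,9α-triol; 19 hex-2-ynoic acid (2.4 equiv in all, one equivalent for each of the two esters)
Product: 20 3,9-bis(hex-2-ynoate)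
Conditions: 19 (2.4 equiv), DCC (2.4 equiv), DMAP (0.2 equiv), CH2Cl2, −20 to 0 °C
Reagents that add atoms: hex-2-ynoic acid (the second equivalent of 19, which supplies the second acyl group), CCCC#CC(=O)O
Why: Double Steglich esterification should acylate the two equatorial hydroxyls at C3 and C9, each with one molecule of the acid, faster than the axial C8 hydroxyl, which is flanked by two equatorial substituents, and the ynoate is used because it cannot lose alkene geometry during acylation.

Step 14
Reactants: 20 3,9-bis(hex-2-ynoate)
Product: 21 target CNP0420276.1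
Conditions: H2 (1 atm), Lindlar catalyst (Pd/CaCO3 poisoned with Pb(OAc)2), quinoline, EtOAc, rt
Reagents that add atoms: none
Why: Lindlar semihydrogenation should add H2 syn to both conjugated alkynes and give the two Z-enoates, while the poisoned catalyst leaves the 1,1-disubstituted isopropenyl alkene untouched.

**Compound list**
1 | thian-4-one (tetrahydro-4H-thiopyran-4-one) | O=C1CCSCC1 | starting material
2 | 2-chlorothian-4-one (racemic α-chloro sulfide) | O=C1CCSC(Cl)C1 | intermediate
3 | 2,3-dihydro-4H-thiopyran-4-one | O=C1C=CSCC1 | intermediate
4 | 4-(triisopropylsilyloxy)-2H-thiopyran | CC(C)[Si](OC1=CCSC=C1)(C(C)C)C(C)C | intermediate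
5 | 2-methoxy-5-methyl-1,4-benzoquinone | COC1=CC(=O)C(C)=CC1=O | starting material
6 | endo adduct: ring A with C2=C3 triisopropylsilyl enol ether and an S–CH2 bridge from C1 to C4 on the β face (2-thiabicyclo[2.2.2]octene); ring B 8-methoxy-7-ene-6,9-dione; 5β-methyl; 10β-H (cis-fused) | COC1=CC(=O)[C@]2(C)[C@H]3CS[C@H](C=C3O[Si](C(C)C)(C(C)C)C(C)C)[C@@H]2C1=O | intermediate
7 | cis-fused 8-methoxy-4β,5β-dimethyl-3-(triisopropylsilyloxy)decalin-2,7-diene-6,9-dione (10β-H) | COC1=CC(=O)[C@]2(C)[C@@H](C)C(O[Si](C(C)C)(C(C)C)C(C)C)=CC[C@@H]2C1=O | intermediate
8 | lithium C9(O)=C10 dienolate of 7 | COC1=CC(=O)[C@]2(C)[C@@H](C)C(O[Si](C(C)C)(C(C)C)C(C)C)=CCC2=C1[O-].[Li+] | intermediate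
9 | trans-fused 8-methoxy-4β,5β-dimethyl-3-(triisopropylsilyloxy)decalin-2,7-diene-6,9-dione (10α-H) | COC1=CC(=O)[C@]2(C)[C@@H](C)C(O[Si](C(C)C)(C(C)C)C(C)C)=CC[C@H]2C1=O | intermediate
10 | 6β,9β-dihydroxy-8-methoxy-4β,5β-dimethyl-3-(triisopropylsilyloxy)-10α-H-decalin-2,7-diene (carbinol configurations as expected for hydride attack anti to the C5 methyl; C6 is lost and C9 is reset later) | COC1=C[C@@H](O)[C@]2(C)[C@@H](C)C(O[Si](C(C)C)(C(C)C)C(C)C)=CC[C@H]2[C@H]1O | intermediate
11 | 9β-hydroxy-4β,5β-dimethyl-10α-H-decal-6-ene-3,8-dione | O=C1C=C[C@]2(C)[C@@H](C)C(=O)CC[C@H]2[C@H]1O | intermediate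
12 | 3α,9β-dihydroxy-4β,5β-dimethyl-10α-H-decal-6-en-8-one | O=C1C=C[C@]2(C)[C@@H](C)[C@H](O)CC[C@H]2[C@H]1O | intermediate
13 | 3α,9α-dihydroxy-4β,5β-dimethyl-10α-H-decal-6-en-8-one | O=C1C=C[C@]2(C)[C@@H](C)[C@H](O)CC[C@H]2[C@@H]1O | intermediate
14 | 7-iodo-3α,9α-dihydroxy-4β,5β-dimethyl-10α-H-decal-6-en-8-one | O=C1C(I)=C[C@]2(C)[C@@H](C)[C@H](O)CC[C@H]2[C@@H]1O | intermediate
15 | isopropenylboronic acid pinacol ester (2-isopropenyl-4,4,5,5-tetramethyl-1,3,2-dioxaborolane) | CC(=C)B1OC(C)(C)C(C)(C)O1 | starting material
16 | 3α,9α-dihydroxy-7-isopropenyl-4β,5β-dimethyl-10α-H-decal-6-en-8-one | O=C1C(C(C)=C)=C[C@]2(C)[C@@H](C)[C@H](O)CC[C@H]2[C@@H]1O | intermediate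
17 | 3α,9α-dihydroxy-7α-isopropenyl-4β,5β-dimethyl-10α-H-decalin-8-one | C=C(C)[C@@H]1C[C@]2(C)[C@@H](C)[C@H](O)CC[C@H]2[C@H](O)C1=O | intermediate
18 | 7α-isopropenyl-4β,5β-dimethyl-10α-H-decalin-3α,8α,9α-triol | C=C(C)[C@@H]1C[C@]2(C)[C@@H](C)[C@H](O)CC[C@H]2[C@H](O)[C@@H]1O | intermediate
19 | hex-2-ynoic acid | CCCC#CC(=O)O | starting material
20 | 3α,9α-bis(hex-2-ynoyloxy)-8α-hydroxy-7α-isopropenyl-4β,5β-dimethyl-10α-H-decalin | C=C(C)[C@@H]1C[C@]2(C)[C@@H](C)[C@H](OC(=O)C#CCCC)CC[C@H]2[C@H](OC(=O)C#CCCC)[C@@H]1O | intermediate
21 | 3α,9α-bis[(Z)-hex-2-enoyloxy]-8α-hydroxy-7α-isopropenyl-4β,5β-dimethyl-10α-H-decalin (CNP0420276.1) | C=C(C)[C@@H]1C[C@]2(C)[C@@H](C)[C@H](OC(=O)/C=C\CCC)CC[C@H]2[C@H](OC(=O)/C=C\CCC)[C@@H]1O | target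

**Totals and risks**
Total step count: 14. Longest linear sequence: 14 steps (1 to 21); compounds 5, 15 and 19 are bought.

Steps most likely to fail:

1. Step 3 (Proposed new method). What may go wrong: poor face discrimination by the catalyst, reversal of regiochemistry if titanium binds monodentate at the more basic C6 carbonyl instead of chelating, or catalyst inhibition by the sulfide of the diene. Fallback (known chemistry): the route sets out again from 4 and 5 with an uncatalysed thermal Diels–Alder reaction (toluene, 60 °C). Its regiochemistry is intrinsic, because the free C9 carbonyl is the more electron-poor one. It gives the racemate, that is 6 together with its mirror image ent-6 F1. The enantiomers are separated by preparative chromatography on a chiral stationary phase, and the route is rejoined at 6; the enzyme of step 7 would remove any residual minor enantiomer.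

2. Step 4. What may go wrong: over-reduction of ring B on nickel (saturation of C7=C8 or reduction of the ketones) and base-induced β-elimination of the C1 sulfide, which is β to the C9 carbonyl. Fallback: from 6, both ring-B carbonyls are first reduced with LiAlH4 (THF, −40 °C) to the thia-bridged enol-ether diol F2 (carbinol configurations irrelevant), in which the sulfide is the only nickel-sensitive group. Raney Ni then gives the desulfurized cis-fused diol F3. Both allylic alcohols are re-oxidized with activated MnO2 (CH2Cl2, rt), which returns the route to 7.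

3. Step 13. What may go wrong: insufficient rate difference between the equatorial C9 and the axial C8 hydroxyl (over-acylation, or acyl migration within the cis-diol). Fallback: the hydroxyls are differentiated by oxidation level instead of by rate. From 17, where C8 is still a ketone, both hydroxyls are esterified with 19 (2.4 equiv, DCC 2.4 equiv, DMAP cat.) to the bis(hex-2-ynoate) ketone F4. Lindlar semihydrogenation gives the bis[(Z)-hex-2-enoate] ketone F5. The ketone is then reduced with LiBH(s-Bu)3 (1.1 equiv, THF, −78 °C, AcOH quench at −78 °C), which is expected to be faster than conjugate reduction of the β-substituted enoates, and the route is rejoined at 21.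

**Further compounds**
F1 | step 3 | mirror image of adduct 6 (ent-6) | COC1=CC(=O)[C@@]2(C)[C@@H]3CS[C@@H](C=C3O[Si](C(C)C)(C(C)C)C(C)C)[C@H]2C1=O
F2 | step 4 | thia-bridged enol-ether diol (6,9-diol of 6, carbinol epimers) | COC1=CC(O)[C@]2(C)[C@H]3CS[C@H](C=C3O[Si](C(C)C)(C(C)C)C(C)C)[C@@H]2C1O
F3 | step 4 | desulfurized cis-fused enol-ether diol (6,9-diol of 7, carbinol epimers) | COC1=CC(O)[C@]2(C)[C@@H](C)C(O[Si](C(C)C)(C(C)C)C(C)C)=CC[C@@H]2C1O
F4 | step 13 | 3α,9α-bis(hex-2-ynoyloxy)-7α-isopropenyl-4β,5β-dimethyl-10α-H-decalin-8-one | C=C(C)[C@@H]1C[C@]2(C)[C@@H](C)[C@H](OC(=O)C#CCCC)CC[C@H]2[C@H](OC(=O)C#CCCC)C1=O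
F5 | step 13 | 3α,9α-bis[(Z)-hex-2-enoyloxy]-7α-isopropenyl-4β,5β-dimethyl-10α-H-decalin-8-one | C=C(C)[C@@H]1C[C@]2(C)[C@@H](C)[C@H](OC(=O)/C=C\CCC)CC[C@H]2[C@H](OC(=O)/C=C\CCC)C1=O
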